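A small charge of substrate, 0.020 M, opens to the open intermediate, and each open molecule then stands at a fork. It can take partner to give target, meet a second open molecule to give homo product, or meet capture agent to give trapped intermediate. The set-ups asked about bring the same amounts together in different ways.

| setting | elm | ash | oak | birch | south | north | north-east | east |
|---|---|---|---|---|---|---|---|---|
| substrate | 0.020 M | 0.020 M | 0.020 M | 0.020 M | 0.020 M | 0.020 M | 0.020 M (fed, over 2.40 min) | 0.020 M |
| partner | 1 equiv | 0.50 equiv | 2 equiv | 1 equiv | 1.00 equiv (fed, over 2.40 min) | 1.00 equiv | 1.00 equiv | 1.00 equiv |
| capture agent | 2 mM | 2 mM | 2 mM | 1 mM | 2.00 mM | 2.00 mM | 2.00 mM | 2.00 mM |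
| remark | run made earlier | run made earlier | run made earlier | run made earlier | all but partner at the start; partner goes in evenly over 2.40 min, the run ends at 3.0 min | a single well-mixed tank run continuously and read at steady state, 3.0 min in it on average | a stirred flask in which substrate is dosed at a steady rate over 2.40 min without added volume, worked up at 3.0 min | a closed flask charged with all of it at once and left for 3.0 min |
| time |  |  |  |  | 3.0 min |  | 3.0 min | 3.0 min |

elm run (percent of the substrate charged)

| time / min | target / % |
|---|---|
| 0.250 | 10.5 |
| 0.500 | 23.7 |
| 1.33 | 45.6 |
| 3.00 | 63.1 |

ash run (percent of the substrate charged)

| time / s | target / % |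
|---|---|
| 15.0 | 5.7 |
| 40.0 | 17.1 |
| 80.0 | 24.8 |
| 120 | 33.6 |

oak run (percent of the substrate charged)

| time / s | target / % |
|---|---|
| 25.0 | 34.6 |
| 50.0 | 58.8 |
| 80.0 | 74.1 |
| 120 | 82.0 |

birch run (percent of the substrate charged)

| time / s | target / % |
|---|---|
| 25.0 | 18.2 |
| 50.0 | 34.1 |
| 80.0 | 48.4 |
| 120 | 56.7 |

(scatter of a reading: 1 percentage point)

- percentages count the substrate that a species holds: one homo product counts as two
- the stated concentrations are those of everything mixed, before any reaction; amounts are the same in each set-up
- the analysis behind the earlier runs scatters by 1 percentage point, standard deviation
- steps thought possible: 2 open intermediate -> homo product; partner -> decomposition product; partner + open intermediate -> target; substrate -> open intermediate; open intermediate + capture agent -> trapped intermediate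
- the feed brings no volume worth counting
- the earlier runs were made in a closed, stirred flask

- the set-up with the highest amount of target at the outlet or at the end, in percent of the substrate put in ("none" if the first two lie within 2 percentage points) (south / north / north-east / east / none)
- amount of target at the outlet or at the end, in percent of the substrate put in, south
- amount of target at the outlet or at the end, in percent of the substrate put in, north
- amount of target at the outlet or at the end, in percent of the substrate put in, north-east
- amount of target at the outlet or at the end, in percent of the substrate put in, east

Two chemists dispute south, where partner enters over 2.40 min. The first holds that slow feeding turns the fork towards homo product. That view is the forecast, which gives south 30 % (23 % to 38 %), north 48 %, north-east 55 % and east 63 %, so that east is best. In its words, “starving the partner favours the homo product”.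

The second view is my own reckoning, and it starts from a clock. At 80.0 s, oak, with 2 equiv of partner, holds more target than ash, with 0.50 equiv: 74.1 % against 24.8 %. These two runs differ in partner and in no other setting. So I treat the meeting with partner as the rate-limiting step.

When equal charges meet, the share turned into target after a time t is t/(t+τ). Here τ is the meeting time, the time in which half of such a charge has reacted (the second-order half-life). It equals t multiplied by the share not yet target, divided by the share that is. The elm reading at 3.00 min gives 1.75 min, a rough reading, with the opening of substrate and whatever elm lost at the fork inside it.

In south, evenly fed partner spends on average 1.80 min in the flask. Putting that time into the same formula gives 50.6 %, which is more than the forecast's number.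

The simulation gives south 44.3 %, north 47.3 %, north-east 53.1 % and east 62.9 %, so the best set-up is east.

    2 open intermediate → homo product (k = 0.160 M⁻¹ s⁻¹)
    partner → decomposition product (k = 7.90 × 10⁻⁶ s⁻¹)
    partner + open intermediate → target (k = 0.750 M⁻¹ s⁻¹)
    substrate → open intermediate (k = 0.110 s⁻¹)
    open intermediate + capture agent → trapped intermediate (k = 0.180 M⁻¹ s⁻¹)

The first view holds early in south: at 1.50 min, homo product stands higher than target, 26.9 % against 20.8 %. At 3.00 min, south holds more target than homo product, 44.3 % against 33.5 %. The neighbouring flask is like south but holds 0.0050 M of substrate, a quarter of the concentration, with the equivalents kept. By my reckoning the meeting time grows to 7.02 min, and the same average stay gives 20.4 %. That flask ends with 24.3 % of target, while 54.8 % is still open intermediate.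

All runs stem from a simulated flask on assumed constants, noise included.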